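**Plan**

- Retrosynthesis: the C9–O (senecioate) and C8–O (tiglate) ester bonds are cut first, then the C7–isopropenyl bond (epoxide opening), the C4–CH3 bond (cuprate) and, as the one skeletal cut, the C9–C10 bond of ring A.
- Enabling feature: the quaternary C5 of ring B (C1–C2–C3–C4–C5–C10) stands para to the C2 carbonyl, so ring B is a latent 4,4-disubstituted cyclohexa-2,5-dienone whose arms C1=C10 and C3=C4 are enantiotopic. C9 of ring A (C5–C6–C7–C8–C9–C10) can then be an aldehyde carbon on a C6–C7–C8 chain.
- Forward: ring B is made first as the achiral dienone aldehyde 9 (two α′-alkylations, enone transposition, dehydrogenation, ozonolysis); ring A closes in step 6 by a carbene-catalysed Stetter desymmetrisation.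
- Stereochemistry: C5 from the chiral triazolium catalyst; C10 from the tether (cis fusion); C4 from axial cuprate attack on the convex face; C9 from convex-face hydride delivery; C8 and C7 from hydroxyl-directed epoxidation and anti opening by an isopropenyl cuprate.
- The esters go on in the order of hydroxyl accessibility: equatorial C8 first, axial C9 last, after the C2 ketal is removed.

Key step: step 6

Remark on names: locants C1–C10 are those of the target and are used with "decalin" for all bicyclic compounds; β is the face of the C5 methyl group, α the opposite face.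

Assumption: the triazolium antipode named in step 6 is taken to be the one that selects the enone arm leading to (4aR,8aS)-10; if a trial shows the opposite sense, the commercially available mirror-image salt is used with no other change.

**Route**

Step 1
Reactants: 1 3-ethoxycyclohex-2-en-1-one; 2 5-bromopent-1-ene
Product: 3 3-ethoxy-6-(pent-4-en-1-yl)cyclohex-2-en-1-one (racemic)
Conditions: LiN(iPr)2, THF, −78 °C; then 2, DMPU, −78 → 23 °C
Reagents that add atoms: none
Why: Kinetic deprotonation of the vinylogous ester at C6 and SN2 attack on the primary bromide is the Stork–Danheiser α′-alkylation; the new stereocentre forms racemic and is erased at the dienone stage.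

Step 2
Reactants: 3 3-ethoxy-6-(pent-4-en-1-yl)cyclohex-2-en-1-one
Product: 4 3-ethoxy-6-methyl-6-(pent-4-en-1-yl)cyclohex-2-en-1-one (racemic)
Conditions: LiN(iPr)2, THF, −78 °C; then MeI, −78 → 0 °C
Reagents that add atoms: iodomethane, CI
Why: A second Stork–Danheiser α′-alkylation, kept for the small and reactive electrophile MeI, builds the quaternary carbon (later C5) as a racemate that loses its chirality in 7.

Step 3
Reactants: 4 3-ethoxy-6-methyl-6-(pent-4-en-1-yl)cyclohex-2-en-1-one
Product: 6 4-methyl-4-(pent-4-en-1-yl)cyclohex-2-en-1-one (racemic), via allylic alcohol 5 (not isolated)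
Conditions: LiAlH4, Et2O, 0 °C; then 2 M HCl, 23 °C
Reagents that add atoms: water, O
Why: Stork–Danheiser enone transposition: hydride 1,2-reduction gives the allylic alcohol, and aqueous acid hydrolyses the enol ether and expels the hydroxyl to leave the 4,4-disubstituted enone with the terminal alkene untouched.

Step 4
Reactants: 6 4-methyl-4-(pent-4-en-1-yl)cyclohex-2-en-1-one
Product: 7 4-methyl-4-(pent-4-en-1-yl)cyclohexa-2,5-dien-1-one (achiral)
Conditions: DDQ, 1,4-dioxane, reflux
Reagents that add atoms: none
Why: DDQ dehydrogenation of a 4,4-dialkylcyclohexenone through its dienol is the standard entry to cross-conjugated dienones; the quaternary carbon blocks aromatisation and the ring becomes achiral with two enantiotopic enone arms.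

Step 5
Reactants: 7 4-methyl-4-(pent-4-en-1-yl)cyclohexa-2,5-dien-1-one
Product: 9 4-(1-methyl-4-oxocyclohexa-2,5-dien-1-yl)butanal, via secondary ozonide 8 (not isolated)
Conditions: O3, CH2Cl2, −78 °C (Sudan red 7B end point); then PPh3, −78 → 23 °C
Reagents that add atoms: ozone, [O-][O+]=O
Why: Ozonolysis with reductive work-up cleaves the electron-rich monosubstituted alkene far faster than the electron-poor dienone double bonds, and the indicator dye stops the gas at one equivalent.

Step 6
Reactants: 9 4-(1-methyl-4-oxocyclohexa-2,5-dien-1-yl)butanal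
Product: 10 (4aR,8aS)-4a-methyl-4a,5,6,7-tetrahydronaphthalene-2,8(1H,8aH)-dione (cis-fused; C9 ketone, C2 enone with C3=C4, 5β-methyl, 10β-H)
Conditions: (5aS,10bR)-2-(pentafluorophenyl)-5a,10b-dihydro-4H,6H-indeno[2,1-b][1,2,4]triazolo[4,3-d][1,4]oxazin-2-ium tetrafluoroborate (20 mol %), KN(SiMe3)2 (20 mol %), toluene, 23 °C
Reagents that add atoms: none
Why: The triazolylidene freed by the base adds to the aldehyde carbon C9, proton transfer gives the Breslow intermediate, and this acyl-anion equivalent adds 1,4 to C10 of one enone arm before the adduct collapses to the C9 ketone and releases the carbene (intramolecular Stetter reaction). The closest known reaction type is the triazolium-catalysed Stetter desymmetrisation of 4,4-disubstituted cyclohexadienones carrying an aldehyde on a shorter, oxygen-containing tether, together with six-ring Stetter closures of aliphatic aldehydes onto acyclic enones. Ring A (C5–C6–C7–C8–C9–C10) closes in a 6-exo-trig mode. C10 is controlled by the tether, which can reach only the dienone face on which it stands, so H10 ends syn to the C5 methyl (cis fusion); C5 is controlled by the catalyst, whose aminoindanol backbone decides which enantiotopic arm receives the acyl anion. The step needs enantiotopic-group selection and a Stetter pathway that outruns aldol and benzoin reactions of the enolisable aldehyde; the electron-poor N-aryl carbene, the quaternary C5 that folds the chain over the ring, and the unhindered β-CH of the cross-conjugated acceptor serve this, and catalytic base keeps the kinetic cis fusion.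

Step 7
Reactants: 10 (4aR,8aS)-4a-methyl-4a,5,6,7-tetrahydronaphthalene-2,8(1H,8aH)-dione
Product: 11 4β,5β-dimethyl-10βH-decalin-2,9-dione
Conditions: Me2CuLi (from CuI and 2 MeLi), Et2O, −78 → −40 °C; aq NH4Cl
Reagents that add atoms: lithium dimethylcuprate, [Li+].C[Cu-]C
Why: Gilman cuprate 1,4-addition to the enone, which leaves the saturated C9 ketone alone at low temperature; methyl enters C4 axially on the convex β face, anti to the pseudoaxial C5–C6 bond and beside the small H10, because the opposite axial path collides with C9, so the C4 methyl ends cis to the C5 methyl.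

Step 8
Reactants: 11 4β,5β-dimethyl-10βH-decalin-2,9-dione
Product: 12 2,2-(ethylenedioxy)-4β,5β-dimethyl-10βH-decalin-9-one
Conditions: Me3SiOCH2CH2OSiMe3, Me3SiOTf (cat.), CH2Cl2, −78 °C; pyridine quench
Reagents that add atoms: 1,2-bis(trimethylsilyloxy)ethane, C[Si](C)(C)OCCO[Si](C)(C)C
Why: Kinetically controlled silyl-transfer ketalisation (dioxolane formation) favours the C2 carbonyl between two methylene groups over the C9 carbonyl next to the ring-fusion methine, and the aprotic medium at −78 °C does not enolise C9 toward the epimerisable C10.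

Step 9
Reactants: 12 2,2-(ethylenedioxy)-4β,5β-dimethyl-10βH-decalin-9-one
Product: 14 2,2-(ethylenedioxy)-4β,5β-dimethyl-10βH-decal-7-en-9-one, via trimethylsilyl enol ether 13 (not isolated)
Conditions: LiN(iPr)2, THF, −78 °C, then Me3SiCl; then Pd(OAc)2, MeCN, 23 °C
Reagents that add atoms: none
Why: Saegusa–Ito oxidation: the amide base removes a proton from the C8 methylene in preference to the hindered C10 methine, and Pd(OAc)2 converts the resulting silyl enol ether into the C7=C8 enone, the only enone C9 can form since C5 is quaternary.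

Step 10
Reactants: 14 2,2-(ethylenedioxy)-4β,5β-dimethyl-10βH-decal-7-en-9-one
Product: 15 2,2-(ethylenedioxy)-4β,5β-dimethyl-10βH-decal-7-en-9α-ol
Conditions: NaBH4, CeCl3·7H2O, MeOH, −78 °C
Reagents that add atoms: none
Why: Luche 1,2-reduction; hydride should reach C9 from the convex β face beside H10, because the α face is screened by the C10–C1 bond and by ring B folded beneath it, which places the C9 hydroxyl α (trans to H10).

Step 11
Reactants: 15 2,2-(ethylenedioxy)-4β,5β-dimethyl-10βH-decal-7-en-9α-ol
Product: 16 7α,8α-epoxy-2,2-(ethylenedioxy)-4β,5β-dimethyl-10βH-decalin-9α-ol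
Conditions: VO(acac)2 (cat.), tBuOOH, CH2Cl2, 0 → 23 °C
Reagents that add atoms: tert-butyl hydroperoxide, CC(C)(C)OO
Why: Hydroxyl-directed epoxidation: the vanadium alkoxide of the C9 alcohol delivers the peroxide oxygen to the alkene face on which it sits, which sets C7 and C8 as the α-epoxide.

Step 12
Reactants: 16 7α,8α-epoxy-2,2-(ethylenedioxy)-4β,5β-dimethyl-10βH-decalin-9α-ol
Product: 17 2,2-(ethylenedioxy)-7β-isopropenyl-4β,5β-dimethyl-10βH-decalin-8α,9α-diol
Conditions: isopropenylmagnesium bromide (4 equiv), CuI (20 mol %), THF, −30 → 0 °C; aq NH4Cl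
Reagents that add atoms: isopropenylmagnesium bromide, C=C(C)[Mg]Br
Why: Copper-catalysed Grignard opening of the epoxide by SN2 attack with inversion; the cuprate enters C7 from the β face, C7 being remote from the C9 alkoxide and the site of trans-diaxial (Fürst–Plattner) opening in the half-chair that keeps the C9 oxygen pseudoequatorial, so the isopropenyl group becomes β and the C8 hydroxyl stays α.

Step 13
Reactants: 17 2,2-(ethylenedioxy)-7β-isopropenyl-4β,5β-dimethyl-10βH-decalin-8α,9α-diol; 18 tiglic acid [(E)-2-methylbut-2-enoic acid]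
Product: 20 2,2-(ethylenedioxy)-9α-hydroxy-7β-isopropenyl-4β,5β-dimethyl-10βH-decalin-8α-yl (E)-2-methylbut-2-enoate, via tiglic 2,4,6-trichlorobenzoic anhydride 19 (not isolated)
Conditions: 18, 2,4,6-trichlorobenzoyl chloride, Et3N, toluene, 23 °C; then 17, DMAP, 0 °C
Reagents that add atoms: none
Why: Yamaguchi esterification with one equivalent of the mixed anhydride should acylate the equatorial C8 hydroxyl, since the axial C9 hydroxyl lies under ring B, syn-axial to C4 and hydrogen-bonded to the axial ketal oxygen.

Step 14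
Reactants: 20 2,2-(ethylenedioxy)-9α-hydroxy-7β-isopropenyl-4β,5β-dimethyl-10βH-decalin-8α-yl (E)-2-methylbut-2-enoate
Product: 21 9α-hydroxy-7β-isopropenyl-4β,5β-dimethyl-2-oxo-10βH-decalin-8α-yl (E)-2-methylbut-2-enoate
Conditions: AcOH–THF–H2O (3:1:1), 40 °C
Reagents that add atoms: water, O
Why: Acid hydrolysis of the dioxolane under mild aqueous conditions that spare the enoate ester and the isopropenyl group; no stereocentre next to the new ketone can epimerise, and removing the ketal uncovers the C9 hydroxyl for the last acylation.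

Step 15
Reactants: 21 9α-hydroxy-7β-isopropenyl-4β,5β-dimethyl-2-oxo-10βH-decalin-8α-yl (E)-2-methylbut-2-enoate; 22 3-methylbut-2-enoic acid
Product: 24 7β-isopropenyl-4β,5β-dimethyl-9α-(3-methylbut-2-enoyloxy)-2-oxo-10βH-decalin-8α-yl (E)-2-methylbut-2-enoate (CNP0181050.1), via 3-methylbut-2-enoic 2,4,6-trichlorobenzoic anhydride 23 (not isolated)
Conditions: 22, 2,4,6-trichlorobenzoyl chloride, Et3N, toluene, 23 °C; then 21, DMAP, 60 °C
Reagents that add atoms: none
Why: Yamaguchi esterification of the one remaining hydroxyl, the hindered axial C9 alcohol, with the DMAP-activated mixed anhydride at raised temperature gives the senecioate and completes the target.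

**Compound list**

1 | 3-ethoxycyclohex-2-en-1-one | CCOC1=CC(=O)CCC1 | starting material
2 | 5-bromopent-1-ene | C=CCCCBr | starting material
3 | 3-ethoxy-6-(pent-4-en-1-yl)cyclohex-2-en-1-one (racemic) | CCOC1=CC(=O)C(CCCC=C)CC1 | intermediate
4 | 3-ethoxy-6-methyl-6-(pent-4-en-1-yl)cyclohex-2-en-1-one (racemic) | CCOC1=CC(=O)C(C)(CCCC=C)CC1 | intermediate
5 | 3-ethoxy-6-methyl-6-(pent-4-en-1-yl)cyclohex-2-en-1-ol (diastereomer mixture) | CCOC1=CC(O)C(C)(CCCC=C)CC1 | intermediate (not isolated)
6 | 4-methyl-4-(pent-4-en-1-yl)cyclohex-2-en-1-one (racemic) | C=CCCCC1(C)C=CC(=O)CC1 | intermediate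
7 | 4-methyl-4-(pent-4-en-1-yl)cyclohexa-2,5-dien-1-one | C=CCCCC1(C)C=CC(=O)C=C1 | intermediate
8 | 4-methyl-4-[3-(1,2,4-trioxolan-3-yl)propyl]cyclohexa-2,5-dien-1-one | O=C1C=CC(C)(CCCC2OCOO2)C=C1 | intermediate (not isolated)
9 | 4-(1-methyl-4-oxocyclohexa-2,5-dien-1-yl)butanal | O=CCCCC1(C)C=CC(=O)C=C1 | intermediate
10 | (4aR,8aS)-4a-methyl-4a,5,6,7-tetrahydronaphthalene-2,8(1H,8aH)-dione | C1C[C@@]2(C)[C@H](CC(=O)C=C2)C(=O)C1 | intermediate
11 | 4β,5β-dimethyl-10βH-decalin-2,9-dione | C1C[C@@]2(C)[C@H](CC(=O)C[C@@H]2C)C(=O)C1 | intermediate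
12 | 2,2-(ethylenedioxy)-4β,5β-dimethyl-10βH-decalin-9-one | C1C[C@@]2(C)[C@H](CC3(OCCO3)C[C@@H]2C)C(=O)C1 | intermediate
13 | 2,2-(ethylenedioxy)-4β,5β-dimethyl-9-(trimethylsilyloxy)-10βH-decal-8-ene | C1C[C@@]2(C)[C@H](CC3(OCCO3)C[C@@H]2C)C(O[Si](C)(C)C)=C1 | intermediate (not isolated)
14 | 2,2-(ethylenedioxy)-4β,5β-dimethyl-10βH-decal-7-en-9-one | C=1C[C@@]2(C)[C@H](CC3(OCCO3)C[C@@H]2C)C(=O)C=1 | intermediate
15 | 2,2-(ethylenedioxy)-4β,5β-dimethyl-10βH-decal-7-en-9α-ol | C=1C[C@@]2(C)[C@H](CC3(OCCO3)C[C@@H]2C)[C@H](O)C=1 | intermediate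
16 | 7α,8α-epoxy-2,2-(ethylenedioxy)-4β,5β-dimethyl-10βH-decalin-9α-ol | [C@@H]14C[C@@]2(C)[C@H](CC3(OCCO3)C[C@@H]2C)[C@H](O)[C@@H]1O4 | intermediate
17 | 2,2-(ethylenedioxy)-7β-isopropenyl-4β,5β-dimethyl-10βH-decalin-8α,9α-diol | C=C(C)[C@H]1C[C@@]2(C)[C@H](CC3(OCCO3)C[C@@H]2C)[C@H](O)[C@@H]1O | intermediate
18 | tiglic acid | C/C=C(\C)C(=O)O | starting material
19 | tiglic 2,4,6-trichlorobenzoic anhydride | C/C=C(\C)C(=O)OC(=O)c1c(Cl)cc(Cl)cc1Cl | intermediate (not isolated)
20 | 2,2-(ethylenedioxy)-9α-hydroxy-7β-isopropenyl-4β,5β-dimethyl-10βH-decalin-8α-yl (E)-2-methylbut-2-enoate | C=C(C)[C@H]1C[C@@]2(C)[C@H](CC3(OCCO3)C[C@@H]2C)[C@H](O)[C@@H]1OC(=O)/C(C)=C/C | intermediate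
21 | 9α-hydroxy-7β-isopropenyl-4β,5β-dimethyl-2-oxo-10βH-decalin-8α-yl (E)-2-methylbut-2-enoate | C=C(C)[C@H]1C[C@@]2(C)[C@H](CC(=O)C[C@@H]2C)[C@H](O)[C@@H]1OC(=O)/C(C)=C/C | intermediate
22 | 3-methylbut-2-enoic acid | CC(C)=CC(=O)O | starting material
23 | 3-methylbut-2-enoic 2,4,6-trichlorobenzoic anhydride | CC(C)=CC(=O)OC(=O)c1c(Cl)cc(Cl)cc1Cl | intermediate (not isolated)
24 | 7β-isopropenyl-4β,5β-dimethyl-9α-(3-methylbut-2-enoyloxy)-2-oxo-10βH-decalin-8α-yl (E)-2-methylbut-2-enoate (CNP0181050.1) | C=C(C)[C@H]1C[C@@]2(C)[C@H](CC(=O)C[C@@H]2C)[C@H](OC(=O)C=C(C)C)[C@@H]1OC(=O)/C(C)=C/C | target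

**Step count and risks**

Total step count: 15. Longest linear sequence: 15 steps (1 to 24); 2, 18 and 22 are purchased.

Steps most likely to fail:

Step 6. The acyl-anion closure may be outpaced by aldol-type self-condensation of the enolisable aldehyde, or the carbene may tell the two enone arms apart poorly. In the fallback a nitronate takes the role of C9 and forms the same C9–C10 bond. Setting out from aldehyde 9, NaBH4 in MeOH–CH2Cl2 at −78 °C should reduce only the aldehyde to 4-(4-hydroxybutyl)-4-methylcyclohexa-2,5-dien-1-one F1. Iodine, PPh3 and imidazole then give 4-(4-iodobutyl)-4-methylcyclohexa-2,5-dien-1-one F2, and NaNO2 in DMF gives 4-methyl-4-(4-nitrobutyl)cyclohexa-2,5-dien-1-one F3. A bifunctional cinchona-alkaloid thiourea should mediate the enantioselective intramolecular nitro-Michael addition (6-exo-trig, cis fusion again imposed by the tether) to (4aR,8aS)-4a-methyl-8-nitro-4a,5,6,7,8,8a-hexahydronaphthalen-2(1H)-one F4. A Nef reaction (KOH, MeOH; then cold aqueous H2SO4) turns the nitro-bearing carbon into the C9 ketone and comes back to the route at 10.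

Step 12. The cuprate may open the epoxide slowly because its axial path to C7 passes the C5 methyl group, so that attack at C8 or bromohydrin formation by the magnesium halide competes.

Step 8. Ketal formation may discriminate too little between the C2 and C9 carbonyls, or traces of acid may enolise C9 toward C10 and erode the cis ring fusion. In the fallback the two carbonyls are told apart while C2 is still an enone. Setting out from 10, NaBH4 in EtOH at −20 °C should reduce only the saturated C9 ketone (the selectivity known from the Wieland–Miescher ketone) to 9-hydroxy-5β-methyl-10βH-decal-3-en-2-one F5, the carbinol configuration being immaterial. Excess Me2CuLi adds the C4 methyl to give 9-hydroxy-4β,5β-dimethyl-10βH-decalin-2-one F6, and ethylene glycol with PPTS ketalises the only carbonyl to give 2,2-(ethylenedioxy)-4β,5β-dimethyl-10βH-decalin-9-ol F7. Dess–Martin periodinane reoxidises C9 and comes back to the route at 12.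

**Further compounds**

F1 | step 6 | 4-(4-hydroxybutyl)-4-methylcyclohexa-2,5-dien-1-one | OCCCCC1(C)C=CC(=O)C=C1
F2 | step 6 | 4-(4-iodobutyl)-4-methylcyclohexa-2,5-dien-1-one | ICCCCC1(C)C=CC(=O)C=C1
F3 | step 6 | 4-methyl-4-(4-nitrobutyl)cyclohexa-2,5-dien-1-one | O=[N+]([O-])CCCCC1(C)C=CC(=O)C=C1
F4 | step 6 | (4aR,8aS)-4a-methyl-8-nitro-4a,5,6,7,8,8a-hexahydronaphthalen-2(1H)-one | C1C[C@@]2(C)[C@H](CC(=O)C=C2)C([N+](=O)[O-])C1
F5 | step 8 | 9-hydroxy-5β-methyl-10βH-decal-3-en-2-one | C1C[C@@]2(C)[C@H](CC(=O)C=C2)C(O)C1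
F6 | step 8 | 9-hydroxy-4β,5β-dimethyl-10βH-decalin-2-one | C1C[C@@]2(C)[C@H](CC(=O)C[C@@H]2C)C(O)C1
F7 | step 8 | 2,2-(ethylenedioxy)-4β,5β-dimethyl-10βH-decalin-9-ol | C1C[C@@]2(C)[C@H](CC3(OCCO3)C[C@@H]2C)C(O)C1
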